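- Start from the question: how much target do west and south-east hold at the end, and does it beat isomer of the product A?

- which of the two there is more of at the end, west (isomer of the product A / target)
- which of the two there is more of at the end, south-east (isomer of the product A / target)
- target at the end, in percent of the substrate charged, west
- target at the end, in percent of the substrate charged, south-east

common to all: substrate 0.19 M
- larch: reagent 2.6 equiv; temperature 60 °C; run made earlier
- west: reagent 1.30 equiv; temperature 60 °C; time 8.0 h
- south-east: reagent 1.30 equiv; temperature 80 °C; time 8.0 h

- larch (time / min: target / %, substrate / %): 4.00: 0, 98.4; 6.00: 0.6, 98.5; 10.0: 0.1, 96.8; 20.0: 1.4, 93.5; 30.0: 2.3, 91.6; 50.0: 5.5, 86.1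

(standard deviation of a reading: 0.5 percentage points)

- the earlier runs do not show what temperature does; that part of a forecast is a guess
- a reading or a percentage of target counts all its forms, free or not

- Take the last larch reading, which stands farthest above the scatter: 86.1% of the substrate is left at 50.0 min, so 13.9% is lost, while 5.5% is target.
- Divide the two to get the target share, target found per substrate lost, the integral selectivity: 39.6%.
- Treat it as a reading: at 30.0 min it stood at 27.4%, so it is still climbing. My own bet is that it stops here and that the rest of the lost substrate stays as isomer of the product A.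
- Then write target = share × (one − fraction left). The rest, 60.4%, exceeds 39.6%, so on this bet isomer of the product A leads in both flasks.
- Now get the fraction left. In larch, ln(charged/left)/time gives 0.00299 min⁻¹ at [reagent] = 0.494 M.
- Assume, untested, first order in reagent and one reagent per substrate. Then [reagent] − [substrate] stays at 0.0570 M in west, and integrating the rate law leaves 56.1% of the substrate after 8.0 h.
- So my west figure is 17.4% target. For south-east the temperature effect is a guess, but the fraction left cannot go below zero, so on a fixed share target stays under 39.6%.
- The forecast differs. It puts target ahead in west at 41% (24% to 65%), and target ahead in south-east at 76% (45% to 93%). Its ground is that the unaccounted material “levels off, which suggests an intermediate, probably isomer A, passing on to target”. Its 41% lies above my 17.4%, and its 76% lies above my ceiling.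
- West gives 18.8% target and south-east 28.8%, with isomer of the product A ahead at 32.1% and 57.5%. Substrate left at the end is 46.2% in west and 8.47% in south-east. Multiply the substrate lost by the share: 39.6% gives 21.3% for west and 36.2% for south-east, both above the flasks' values, whose own shares are 34.9% and 31.5%.

    substrate ⇌ tight pair (K = 0.00840, k = 0.276 h⁻¹, Ea = 99.0 kJ mol⁻¹, ΔH = 18.0 kJ mol⁻¹)
    tight pair ⇌ loose pair (K = 3.34, k = 630 h⁻¹, Ea = 77.0 kJ mol⁻¹, ΔH = −3.00 kJ mol⁻¹)
    reagent + tight pair → target (k = 40.6 L mol⁻¹ h⁻¹, Ea = 65.0 kJ mol⁻¹)
    reagent + loose pair → isomer of the product A (k = 19.7 L mol⁻¹ h⁻¹, Ea = 73.0 kJ mol⁻¹)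
    target ⇌ isomer of the product B (K = 1.30, k = 0.178 h⁻¹, Ea = 116 kJ mol⁻¹, ΔH = −46.0 kJ mol⁻¹)
    reagent + target ⇌ idle adduct, settled at all times (K = 49.0 L mol⁻¹, ΔH = 27.0 kJ mol⁻¹)
    loose pair → side product (k = 0.0235 h⁻¹, Ea = 103 kJ mol⁻¹)
    (constants at 60 °C)

- Try a neighbour of south-east, the same flask with 0.780 equiv of reagent: at the end 30% of its substrate is left, so the share gives 27.7% target. The computed flask holds 18.4% target beside 42.3% isomer of the product A.

The data come from a simulation for substances that don't exist; the scatter is artificial.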